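Late in both runs the target still creeps upward, and that creep is a rate that can be read, so the examination is about which concentration stands behind it.

| setting | elm | birch | flask |
|---|---|---|---|
| electrophile | 0.087 M | 0.20 M | 0.13 M |
| free base | 0.065 M | 0.065 M | 0.0650 M |
| protonated nucleophile | 0.26 M | 0.26 M | 0.260 M |
| remark | run made earlier | run made earlier |  |
| time |  |  | 2.5 h |

| run | time / min | electrophile / % | target / % |
|---|---|---|---|
| elm | 10.0 | 95.3 | 4.7 |
| elm | 15.0 | 94.3 | 5.1 |
| elm | 20.0 | 94.5 | 5.4 |
| elm | 30.0 | 89.5 | 11.9 |
| elm | 50.0 | 85.9 | 12.6 |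
| elm | 80.0 | 87.2 | 15.4 |
| elm | 120 | 84.5 | 17.6 |
| birch | 6.00 | 98.3 | 2.8 |
| birch | 20.0 | 94.4 | 7.4 |
| birch | 30.0 | 90.9 | 7.7 |
| birch | 50.0 | 91.8 | 10.3 |
| birch | 80.0 | 87.3 | 11.6 |
| birch | 90.0 | 86.8 | 11.4 |
| birch | 120 | 85.3 | 14.2 |

(scatter of a reading: 1 percentage point)

* part of the electrophile that has reacted at 2.5 h
* share of the unused nucleophile that is free and not bound as protonated nucleophile, at 2.5 h

- the numbers in the tables scatter by 1 percentage point (one standard deviation)
- the earlier runs do not show how much of nucleophile is bound; that part of a forecast is a guess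

Q. What is the order in electrophile?

A. First: the opening slopes are 0.00470 min⁻¹ in elm and 0.00467 min⁻¹ in birch, the same within the scatter, although the charge goes from 0.087 M to 0.20 M. That is a pseudo-first-order constant, so a second concentration sits inside it.

Q. Which one?

A. c(nucleophile). I assume the free base releases it from the protonated nucleophile, so it starts at 0.0650 M; neither run varied this. The specific rate, the first-order constant per unit of c(nucleophile), is then 0.00121 L mol⁻¹ s⁻¹.

Q. And late?

A. From 80.0 min to 120 min the two runs' mean slope, divided by the electrophile left and by the specific rate, reads c(nucleophile) as 0.00977 M, below the start, while the electrophile stands at 84.5% in elm.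

Q. Your weak spot?

A. The tail. I assume c(nucleophile) falls as inverse time, giving 0.00652 M at 2.5 h. Against 0.195 M of protonated nucleophile, that makes fr 3.23%. The mean of the last readings, 15.9%, plus that tail gives c 17.1%.

The forecast differs on fr: it gives 16.5% and 13.5%, reading the curves thus: “That looks like a reversible approach to equilibrium, not simple consumption”.

The flask gives 17.0% and 2.45%, with c(nucleophile) at 0.00517 M.

    nucleophile + acid set free ⇌ protonated nucleophile, settled at all times (K = 3400 L mol⁻¹)
    electrophile + nucleophile ⇌ acid set free + target (K = 1.90, k = 0.00140 L mol⁻¹ s⁻¹)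
    acid set free + free base ⇌ salt of the base, settled at all times (K = 1.00 × 10⁶ L mol⁻¹)
    2 nucleophile → homo dimer (k = 0.00370 L mol⁻¹ s⁻¹)

The specific rate read from the runs, 0.00121 L mol⁻¹ s⁻¹, stands below the scheme's 0.0014 L mol⁻¹ s⁻¹, so the time-means here take the scheme's constant. Counting the forward step alone, this flask's 17.0% means a time-mean c(nucleophile) of 0.0148 M. The neighbouring flask changes one setting, 0.26 M of free base, which on the read specific rate raises the start constant from 0.00472 min⁻¹ to 0.0189 min⁻¹. It ends with 31.8% reacted, by the same forward reckoning a time-mean of 0.0304 M. At 2.50 h its c(nucleophile) is 0.00467 M, a constant of 3.92 × 10⁻⁴ min⁻¹, and 10.7% of its unused nucleophile is free.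

The numbers in the tables are simulated with made-up constants, and the scatter is random.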